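Count where the L goes in each flask, starting with Saturday's.

    G + L → G.L (k1 = 28 M⁻¹ s⁻¹)
    J + L → J.L (k2 = 0.77 M⁻¹ s⁻¹)
    Q + L → Q.L (k3 = 12 M⁻¹ s⁻¹)
    L + G.L → L.G.L (k4 = 12 M⁻¹ s⁻¹)

| setting | Saturday's | Monday's | Thursday's | Wednesday's | Friday's |
|---|---|---|---|---|---|
| G | 0.050 M | 0.050 M | 0.050 M | 0.050 M | 0.050 M |
| L | 0.00500 M | 0.0150 M | 0.0500 M | 0.150 M | 0.400 M |
| J | 0.0500 M | 0.0500 M | 0.0500 M | 0.0500 M | 0.0500 M |
| Q | 0.0500 M | 0.0500 M | 0.0500 M | 0.0500 M | 0.0500 M |
| time | 1.0 min | 1.0 min | 1.0 min | 1.0 min | 1.0 min |

1. amount of G.L at the end, in percent of the G charged for Saturday's, Monday's, Thursday's, Wednesday's, Friday's, in this order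
2. how that number moves from the first to the last of them (falls all the way / hardly changes / rises, then falls / rises all the way / falls, then rises)

- "hardly changes" means that all values lie within two and a half points (for a concentration: within two and a half percent of the largest)
- run time (Saturday's): 1.0 min

In Saturday's flask L is the limiting reagent, at 0.00500 M against 0.050 M of G. With G, J and Q as charged, L has a half-life of 0.340 s, far shorter than the run, so this reckoning counts the whole charge as used. One L makes one G.L, which gives a first upper bound of 10.0% of the G charged.

G, J and Q compete for that L. G's share at the charge is 68.7%, the rate of G + L over the summed rates at which G, J and Q take L. G has a larger constant than J or Q, so it thins proportionally faster and its share can fall from there but not rise. The upper bound tightens to 6.87%.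

For the lower bound, take the worst state. G has lost the whole charge of L, G.L stands at that same amount, and each L taken by G.L removes one G.L. The net share is then 61.3%, which gives 6.13%.

The forecast puts Saturday's at 6.6%, inside this bracket, on the grounds that “G and Q take almost all of it and J takes very little”. For the row it expects rises, then falls.

The simulation gives rises, then falls, with the turn near 0.076 M of L.

| Flask | G.L, forecast | G.L | L.G.L |
|---|---|---|---|
| Saturday's | 6.6% | 6.65% | 0.101% |
| Monday's | 18.6% | 18.7% | 0.917% |
| Thursday's | 46.7% | 46.6% | 10.4% |
| Wednesday's | 10.3% | 10.2% | 89.6% |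
| Friday's | 0% | 0% | 100% |

Saturday's 6.65% stands inside the bracket. Monday's flask has the same charges of G, J and Q, hence the same share, so its 0.0150 M of L gives an upper bound of 20.6%, and it holds 18.7%. The row turns down mainly because of the step from L + G.L to L.G.L. With that step taken away, Friday's flask ends at 100% of G.L, against 0% with it.

Its constants are assumed, and the outcome is calculated.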